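**Retrosynthetic overview**
1. The last operation is neutral hydrogenolysis of the 2',4'-bis(benzyl) ether of the flavone, so the Lewis-acid-labile 5-OMe never meets a demethylating reagent.
2. Key disconnection: ring C is cut in one stroke into three components, an o-iodophenol (ring A with O1), CO (C4) and an arylacetylene (C2, C3 and ring B). They are joined by a palladium-catalysed carbonylative annulation, so no acetophenone, chalcone or Baker–Venkataraman diketone is used.
3. Ring A partner: 2-iodo-3,4,5,6-tetramethoxyphenol, made from symmetric 1,2,3,4-tetramethoxybenzene by ortho-lithiation, borylation and oxidation, then iodination of the only C–H left.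
4. Ring B partner: the arylacetylene, made from 2,4-dihydroxy-5-methoxybenzaldehyde by double benzylation and Ohira–Bestmann homologation.
5. Ring order: rings A and B are bought as arenes, and ring C is the only ring formed (step 5).

Assumption: the target has no stereocentre, no stereogenic double bond and no hindered axis, so it is achiral and needs no stereocontrol. Compounds 1 and 6 are taken as catalogue chemicals.

**Step 1**
Reactants: 1 1,2,3,4-tetramethoxybenzene
Product: 4 2,3,4,5-tetramethoxyphenol, via aryllithium 2 (not isolated), via dimethyl arylboronate 3 (not isolated)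
Conditions: n-BuLi, TMEDA, THF, 0 °C to rt; B(OMe)3, −78 °C to rt; AcOH, 30% aq H2O2, 0 °C to rt
Reagents that add atoms: n-butyllithium [Li]CCCC (Li of 2); trimethyl borate COB(OC)OC (B(OMe)2 of 3); hydrogen peroxide OO (O of 4)
Why: Directed ortho-metalation can give only one aryllithium because the two free positions of 1 are equivalent by symmetry, and borate trapping followed by the peroxide-induced boron-to-oxygen 1,2-aryl shift (arylboronate oxidation) delivers the phenol; no stereocentre is formed.

**Step 2**
Reactants: 4 2,3,4,5-tetramethoxyphenol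
Product: 5 2-iodo-3,4,5,6-tetramethoxyphenol
Conditions: NIS (1.05 equiv), MeCN, 0 °C, dark
Reagents that add atoms: N-iodosuccinimide O=C1CCC(=O)N1I
Why: Electrophilic aromatic iodination of a strongly activated phenol whose single remaining ring C–H lies ortho to OH, so the substrate fixes the regiochemistry, and a neutral iodine source at 0 °C limits oxidation to the quinone.

**Step 3**
Reactants: 6 2,4-dihydroxy-5-methoxybenzaldehyde
Product: 7 2,4-bis(benzyloxy)-5-methoxybenzaldehyde
Conditions: BnBr (2.5 equiv), K2CO3, DMF, 60 °C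
Reagents that add atoms: benzyl bromide BrCc1ccccc1
Why: Double Williamson ether synthesis, in which heat and excess BnBr also alkylate the 2-OH that is hydrogen-bonded to the aldehyde.

**Step 4**
Reactants: 7 2,4-bis(benzyloxy)-5-methoxybenzaldehyde
Product: 9 1,5-bis(benzyloxy)-2-ethynyl-4-methoxybenzene, via diazoalkene 8 (not isolated)
Conditions: dimethyl (1-diazo-2-oxopropyl)phosphonate, K2CO3, MeOH–THF, rt
Reagents that add atoms: dimethyl (1-diazo-2-oxopropyl)phosphonate CC(=O)C(=[N+]=[N-])P(=O)(OC)OC
Why: Ohira–Bestmann variant of the Seyferth–Gilbert homologation, in which a Horner–Wadsworth–Emmons-type olefination gives diazoalkene 8, and 8 loses N2 and undergoes a 1,2-hydride shift to the terminal alkyne under mild base that leaves aryl ethers untouched.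

**Step 5 (key step)**
Reactants: 5 2-iodo-3,4,5,6-tetramethoxyphenol; 9 1,5-bis(benzyloxy)-2-ethynyl-4-methoxybenzene
Product: 12 2-[2,4-bis(benzyloxy)-5-methoxyphenyl]-5,6,7,8-tetramethoxy-4H-chromen-4-one, via hydroxyaryl ynone 10 (not isolated), via diethylamino enone 11 (not isolated)
Conditions: PdCl2(dppf) (5 mol %), CO (10 bar), Et2NH (solvent), 110 °C, autoclave, copper-free
Reagents that add atoms: carbon monoxide [C-]#[O+]; diethylamine CCNCC (held only in 11, given back on ring closure)
Why: Palladium-catalysed carbonylative Sonogashira-type coupling and annulation of an o-iodophenol with a terminal alkyne, in which zerovalent palladium formed in situ inserts into the carbon–iodine bond, CO insertion under pressure outruns direct alkynylation for this electron-rich, doubly ortho-substituted aryl, coupling with 9 gives ynone 10, and conjugate addition of Et2NH to give 11 steers the phenol oxygen to 6-endo addition–elimination (flavone) instead of 5-exo attack (aurone); no stereocentre is formed.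

**Step 6**
Reactants: 12 2-[2,4-bis(benzyloxy)-5-methoxyphenyl]-5,6,7,8-tetramethoxy-4H-chromen-4-one
Product: 13 2-(2,4-dihydroxy-5-methoxyphenyl)-5,6,7,8-tetramethoxy-4H-chromen-4-one (target)
Conditions: H2 (1 atm), 10% Pd/C, EtOAc–MeOH, rt, stopped after uptake of 2 equiv
Reagents that add atoms: none
Why: Catalytic hydrogenolysis of the two benzyl aryl ethers under neutral conditions keeps all five methyl ethers (including the labile 5-OMe), avoids base- or acid-induced ring opening of the 2'-hydroxyflavone, and runs much faster than reduction of the pyranone C2=C3 bond.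

**Compound list**
1 | 1,2,3,4-tetramethoxybenzene | COc1ccc(OC)c(OC)c1OC | starting material
2 | (2,3,4,5-tetramethoxyphenyl)lithium | [Li]c1cc(OC)c(OC)c(OC)c1OC | intermediate
3 | dimethyl (2,3,4,5-tetramethoxyphenyl)boronate | COB(OC)c1cc(OC)c(OC)c(OC)c1OC | intermediate
4 | 2,3,4,5-tetramethoxyphenol | Oc1cc(OC)c(OC)c(OC)c1OC | intermediate
5 | 2-iodo-3,4,5,6-tetramethoxyphenol | Oc1c(I)c(OC)c(OC)c(OC)c1OC | intermediate
6 | 2,4-dihydroxy-5-methoxybenzaldehyde | COc1cc(C=O)c(O)cc1O | starting material
7 | 2,4-bis(benzyloxy)-5-methoxybenzaldehyde | COc1cc(C=O)c(OCc2ccccc2)cc1OCc1ccccc1 | intermediate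
8 | 1,5-bis(benzyloxy)-2-(2-diazoethenyl)-4-methoxybenzene | COc1cc(C=C=[N+]=[N-])c(OCc2ccccc2)cc1OCc1ccccc1 | intermediate
9 | 1,5-bis(benzyloxy)-2-ethynyl-4-methoxybenzene | COc1cc(C#C)c(OCc2ccccc2)cc1OCc1ccccc1 | intermediate
10 | 3-[2,4-bis(benzyloxy)-5-methoxyphenyl]-1-(2-hydroxy-3,4,5,6-tetramethoxyphenyl)prop-2-yn-1-one | COc1cc(C#CC(=O)c2c(O)c(OC)c(OC)c(OC)c2OC)c(OCc2ccccc2)cc1OCc1ccccc1 | intermediate
11 | (E)-3-[2,4-bis(benzyloxy)-5-methoxyphenyl]-3-(diethylamino)-1-(2-hydroxy-3,4,5,6-tetramethoxyphenyl)prop-2-en-1-one | CCN(CC)/C(=C/C(=O)c1c(O)c(OC)c(OC)c(OC)c1OC)c1cc(OC)c(OCc2ccccc2)cc1OCc1ccccc1 | intermediate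
12 | 2-[2,4-bis(benzyloxy)-5-methoxyphenyl]-5,6,7,8-tetramethoxy-4H-chromen-4-one | COc1cc(-c2cc(=O)c3c(OC)c(OC)c(OC)c(OC)c3o2)c(OCc2ccccc2)cc1OCc1ccccc1 | intermediate
13 | 2-(2,4-dihydroxy-5-methoxyphenyl)-5,6,7,8-tetramethoxy-4H-chromen-4-one (achiral) | COc1cc(-c2cc(=O)c3c(OC)c(OC)c(OC)c(OC)c3o2)c(O)cc1O | target

**Totals:** 6 steps. The longest linear sequence is 4 steps (1 → 4 → 5 → 12 → 13, or 6 → 7 → 9 → 12 → 13).

**Three steps most likely to fail**

**Step 5.** The risks are direct alkynylation followed by closure to the 2-arylbenzofuran, aminocarbonylation to the diethylamide, and sluggish oxidative addition of the hindered, electron-rich iodide.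
- The fallback sets out from 9 and 5 and comes back to the route at 12, passing through 10. It replaces palladium and CO gas by CO2 as the C4 source and an intramolecular acyl transfer.
- Alkyne 9 is deprotonated (n-BuLi, THF, −78 °C) to the lithium acetylide F1.
- A CO2 quench with HCl work-up then gives 3-[2,4-bis(benzyloxy)-5-methoxyphenyl]propiolic acid F2.
- Steglich esterification of F2 with 5 (DCC, DMAP, CH2Cl2) gives the 2-iodoaryl propiolate F3.
- Iodine–magnesium exchange (i-PrMgCl·LiCl, THF, −40 °C) gives the arylmagnesium chloride F4. This undergoes an anionic Fries-type 1,3 oxygen-to-carbon acyl shift and gives ynone 10 after NH4Cl work-up.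
- Warming 10 with Et2NH in DMF closes it through 11 to 12.

**Step 2.** The risk is that electrophilic iodine oxidises the p-methoxyphenol to a trimethoxybenzoquinone instead of substituting it.
- The fallback sets out from 4 and comes back at 5. It delivers iodine to a carbanion rather than to an oxidisable free phenol.
- Phenol 4 is capped (MOMCl, i-Pr2NEt, CH2Cl2) as the methoxymethyl ether F5.
- n-BuLi (THF, −78 to 0 °C) removes the only ring proton, which is flanked by OMOM and OMe, to give the aryllithium F6.
- An I2 quench gives the iodo methoxymethyl ether F7.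
- Catalytic HCl in MeOH at 40 °C releases 5.

**Step 1.** The risks are incomplete lithiation and over-oxidation of the very electron-rich phenol by peroxide.
- The fallback sets out from 1 and comes back at 4. It uses neither an organolithium nor an oxidant.
- NBS (MeCN, 0 °C) monobrominates 1 to 1-bromo-2,3,4,5-tetramethoxybenzene F8.
- Palladium-catalysed hydroxylation (Pd2(dba)3, t-BuXPhos, KOH, dioxane–H2O, 100 °C, then dilute HCl) converts F8 into 4.

**Further compounds**
F1 | step 5 | lithium [2,4-bis(benzyloxy)-5-methoxyphenyl]acetylide | [Li]C#Cc1cc(OC)c(OCc2ccccc2)cc1OCc1ccccc1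
F2 | step 5 | 3-[2,4-bis(benzyloxy)-5-methoxyphenyl]propiolic acid | COc1cc(C#CC(=O)O)c(OCc2ccccc2)cc1OCc1ccccc1
F3 | step 5 | 2-iodo-3,4,5,6-tetramethoxyphenyl 3-[2,4-bis(benzyloxy)-5-methoxyphenyl]propiolate | COc1cc(C#CC(=O)Oc2c(I)c(OC)c(OC)c(OC)c2OC)c(OCc2ccccc2)cc1OCc1ccccc1
F4 | step 5 | 2-(chloromagnesio)-3,4,5,6-tetramethoxyphenyl 3-[2,4-bis(benzyloxy)-5-methoxyphenyl]propiolate | COc1cc(C#CC(=O)Oc2c([Mg]Cl)c(OC)c(OC)c(OC)c2OC)c(OCc2ccccc2)cc1OCc1ccccc1
F5 | step 2 | 1,2,3,4-tetramethoxy-5-(methoxymethoxy)benzene | COCOc1cc(OC)c(OC)c(OC)c1OC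
F6 | step 2 | [2-(methoxymethoxy)-3,4,5,6-tetramethoxyphenyl]lithium | [Li]c1c(OCOC)c(OC)c(OC)c(OC)c1OC
F7 | step 2 | 1-iodo-2-(methoxymethoxy)-3,4,5,6-tetramethoxybenzene | Ic1c(OCOC)c(OC)c(OC)c(OC)c1OC
F8 | step 1 | 1-bromo-2,3,4,5-tetramethoxybenzene | Brc1cc(OC)c(OC)c(OC)c1OC
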